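**Strategy.** The cyclohexene (C1–C6) is opened at its only C=C bond, C4=C5, which is flanked by the two allylic oxygenated carbons C3 and C6. Ring-closing metathesis of an acyclic octa-1,7-diene closes this six-membered carbocycle. The diene is cut from D-mannose: mannose C2–C4 become C1–C3 (C1 made quaternary by stereoretentive hydroxymethylation), mannose C1 plus a vinyl Grignard gives C6/C5, and the 5,6-diol gives C4. The precursor carries the cis C1/C2 diol as an acetonide that holds both vinyl arms syn, and a silylene ring over O6/O7 that keeps C6–OH masked until C2 is acetylated.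

Key step: step 8

Remark on numbering: ring numbering of the target is used throughout, also for acyclic intermediates ("future C…"). C1 = quaternary carbinol carbon bearing OH and C7H2OBz, C2 = CH–OAc, C3 = CH–OBz, C4=C5, C6 = CH–OH; the target is then (1R,2S,3R,6S). Mapping: mannose C1→C6, C2→C1, C3→C2, C4→C3, C5→C4; the formaldehyde carbon is C7 and the Grignard CH is C5. Compounds 3 and 4 are used as anomeric mixtures, since the anomeric centre is destroyed in step 3.

Step 1
Reactants: 1 2,3:5,6-di-O-isopropylidene-α-D-mannofuranose; 2 formaldehyde (37% aqueous)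
Product: 3 2-C-(hydroxymethyl)-2,3:5,6-di-O-isopropylidene-D-mannofuranose
Conditions: aq. CH2O, K2CO3, MeOH, 65 °C
Reagents that add atoms: none
Why: Crossed aldol (Tollens-type hydroxymethylation) of the ring-opened aldehyde, in which the enolate carbon held in the dioxolane takes formaldehyde on the face anti to the side chain of the neighbouring ring carbon, so CH2OH replaces H with retention, the lactol re-closes and the quaternary centre (future C1) is set.

Step 2
Reactants: 3 2-C-(hydroxymethyl)-2,3:5,6-di-O-isopropylidene-D-mannofuranose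
Product: 4 2-C-[(di-tert-butylsilyloxy)methyl]-2,3:5,6-di-O-isopropylidene-D-mannofuranose
Conditions: t-Bu2SiHCl (1.05 equiv), imidazole, DMF, 0 °C
Reagents that add atoms: di-tert-butylchlorosilane, CC(C)(C)[SiH](Cl)C(C)(C)C
Why: Selective O-silylation of the primary hydroxyl over the hindered hemiacetal hydroxyl should give a bulky, non-chelating hydrosilyl ether whose Si–H bond is kept for step 4.

Step 3
Reactants: 4 2-C-[(di-tert-butylsilyloxy)methyl]-2,3:5,6-di-O-isopropylidene-D-mannofuranose; 5 vinylmagnesium bromide
Product: 7 (3S)-1,2-dideoxy-4-C-[(di-tert-butylsilyloxy)methyl]-4,5:7,8-di-O-isopropylidene-D-glycero-D-galacto-oct-1-enitol, via open-chain aldehyde 6 (not isolated)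
Conditions: CH2=CHMgBr (4 equiv), THF, −78 → 0 °C; aq. NH4Cl
Reagents that add atoms: none
Why: Grignard addition to a lactol: the first equivalent deprotonates and opens it to aldehyde 6, magnesium is chelated between the carbonyl oxygen and the dioxolane oxygen on future C1 (the silyl ether oxygen does not compete), and vinyl should add anti to the future C2–C3 arm (Cram chelate) to give the (S)-carbinol at future C6, threo to O1, by analogy with 5-O-silyl-2,3-O-isopropylidene furanoses.

Step 4
Reactants: 7 (3S)-1,2-dideoxy-4-C-[(di-tert-butylsilyloxy)methyl]-4,5:7,8-di-O-isopropylidene-D-glycero-D-galacto-oct-1-enitol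
Product: 8 di-tert-butylsilylene (1,3-dioxa-2-silinane) bridging O6 and O7 of the octenitol skeleton of 7, with the future C3 hydroxyl free
Conditions: KOt-Bu (10 mol %), THF, 0 °C → rt
Reagents that add atoms: none
Why: Base-catalysed dehydrogenative Si–O coupling (alcoholysis of a hydrosilane): the C6 alkoxide attacks the silicon held 1,3 to it, H2 is lost and the six-membered ring should close in preference to the seven-membered ring through O3, leaving O3–H as the only free hydroxyl.

Step 5
Reactants: 8 silylene with free future C3 hydroxyl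
Product: 9 3-O-benzoate of 8
Conditions: BzCl, pyridine, DMAP (cat.), CH2Cl2, 0 °C → rt
Reagents that add atoms: benzoyl chloride, O=C(Cl)c1ccccc1
Why: DMAP-catalysed acylation of the single remaining secondary hydroxyl, with no selectivity required.

Step 6
Reactants: 9 3-O-benzoate of 8
Product: 10 terminal diol (future C4 secondary OH and its CH2OH) with internal acetonide, silylene and benzoate retained
Conditions: AcOH–H2O (7:3), 40 °C
Reagents that add atoms: none
Why: Selective acetal hydrolysis, since the terminal dioxolane hydrolyses faster than the internal dioxolane on the tertiary/secondary diol, and the dioxasilinane and the benzoate tolerate aqueous acetic acid.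

Step 7
Reactants: 10 terminal diol
Product: 12 octa-1,7-diene with 3-O-benzoyl and 1,2-O-isopropylidene and 6,7-O-di-tert-butylsilylene groups, via primary iodide 11 (not isolated)
Conditions: PPh3, I2, imidazole, toluene, 80 °C
Reagents that add atoms: none
Why: Garegg–Samuelsson olefination: the primary hydroxyl is converted into iodide 11, the secondary alkoxyphosphonium then undergoes iodide-induced reductive elimination to the terminal alkene, and no stereocentre is affected.

Step 8
Reactants: 12 octa-1,7-diene
Product: 13 cyclohexene with 3-O-benzoyl, 1,2-O-isopropylidene (cis-fused dioxolane) and 6,7-O-di-tert-butylsilylene groups, configuration as in the target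
Conditions: Grubbs II (5 mol %), CH2Cl2 (0.01 M), 40 °C
Reagents that add atoms: none
Why: Ring-closing olefin metathesis: the ruthenium alkylidene exchanges with one terminal vinyl group, the new alkylidene undergoes intramolecular [2+2] cycloaddition with the second vinyl group, and the ruthenacyclobutane cycloreverts to the C4=C5 cyclohexene and Ru=CH2, which leaves as ethene. The closest known reaction type is the RCM of carbohydrate-derived tetraoxygenated octa-1,7-dienes to conduritols and carbasugars. The one ring closed is the six-membered carbocycle C1–C6, formed by joining C4 to C5 as an endocyclic cis alkene, the only geometry this ring size allows. No stereocentre is created: C1, C2 and C3 arrive from mannose C2–C4 and C6 from step 3, and none is touched by the catalyst. The step needs cyclisation to outrun acyclic diene metathesis oligomerisation and unproductive chelation of ruthenium by the allylic benzoate; the cis-fused dioxolane on C1/C2 holds the C3 and C6 arms on the same face, the dioxasilinane restricts rotation about C6–C1, and high dilution with loss of ethene should do the rest.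

Step 9
Reactants: 13 tricyclic cyclohexene
Product: 14 1,2-diol (tertiary C1–OH and secondary C2–OH free) with silylene and 3-O-benzoate retained
Conditions: AcOH–H2O (4:1), 60 °C
Reagents that add atoms: none
Why: Acid-catalysed acetal hydrolysis of the strained cis-fused dioxolane, under conditions the six-membered di-tert-butylsilylene and the ester should survive.

Step 10
Reactants: 14 1,2-diol
Product: 15 2-O-acetate of 14
Conditions: Ac2O, pyridine, 0 °C → rt
Reagents that add atoms: acetic anhydride, CC(=O)OC(C)=O
Why: Acylation of the secondary C2 hydroxyl, as the tertiary C1 hydroxyl is inert without DMAP and O6/O7 are masked in the silylene.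

Step 11
Reactants: 15 2-O-acetate
Product: 16 (1R,2S,3R,6S)-2-acetoxy-3-benzoyloxy-1-(hydroxymethyl)cyclohex-4-ene-1,6-diol
Conditions: HF·pyridine, pyridine/THF, 0 °C → rt
Reagents that add atoms: none
Why: Fluoride-driven Si–O cleavage of the silylene under mildly acidic, buffered conditions that should not provoke acyl migration.

Step 12
Reactants: 16 (1R,2S,3R,6S)-2-acetoxy-3-benzoyloxy-1-(hydroxymethyl)cyclohex-4-ene-1,6-diol
Product: 17 HY-N2634
Conditions: BzCl (1.1 equiv), 2,4,6-collidine, CH2Cl2, −40 → 0 °C
Reagents that add atoms: benzoyl chloride, O=C(Cl)c1ccccc1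
Why: Selective acylation of the primary hydroxyl over the hindered secondary allylic C6 hydroxyl (next to quaternary C1) and the tertiary C1 hydroxyl, using a weak base at low temperature.

**Compound list**

1 | 2,3:5,6-di-O-isopropylidene-α-D-mannofuranose | O[C@H]1O[C@H]([C@H]3COC(C)(C)O3)[C@@H]2OC(C)(C)O[C@H]12 | starting material
2 | formaldehyde | C=O | starting material
3 | 2-C-(hydroxymethyl)-2,3:5,6-di-O-isopropylidene-D-mannofuranose (anomeric mixture) | OC1O[C@H]([C@H]3COC(C)(C)O3)[C@@H]2OC(C)(C)O[C@]12CO | intermediate
4 | 2-C-[(di-tert-butylsilyloxy)methyl]-2,3:5,6-di-O-isopropylidene-D-mannofuranose (anomeric mixture) | OC1O[C@H]([C@H]3COC(C)(C)O3)[C@@H]2OC(C)(C)O[C@]12CO[SiH](C(C)(C)C)C(C)(C)C | intermediate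
5 | vinylmagnesium bromide | C=C[Mg]Br | starting material
6 | open-chain aldehyde form of 4 (not isolated) | O=C[C@@]1(CO[SiH](C(C)(C)C)C(C)(C)C)OC(C)(C)O[C@H]1[C@H](O)[C@H]1COC(C)(C)O1 | intermediate
7 | (3S)-1,2-dideoxy-4-C-[(di-tert-butylsilyloxy)methyl]-4,5:7,8-di-O-isopropylidene-D-glycero-D-galacto-oct-1-enitol | C=C[C@H](O)[C@@]1(CO[SiH](C(C)(C)C)C(C)(C)C)OC(C)(C)O[C@H]1[C@H](O)[C@H]1COC(C)(C)O1 | intermediate
8 | O6,O7-di-tert-butylsilylene (1,3-dioxa-2-silinane), future C3–OH free | C=C[C@@H]1O[Si](C(C)(C)C)(C(C)(C)C)OC[C@@]12OC(C)(C)O[C@H]2[C@H](O)[C@H]1COC(C)(C)O1 | intermediate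
9 | 3-O-benzoate of 8 | C=C[C@@H]1O[Si](C(C)(C)C)(C(C)(C)C)OC[C@@]12OC(C)(C)O[C@H]2[C@H](OC(=O)c2ccccc2)[C@H]1COC(C)(C)O1 | intermediate
10 | terminal diol from 9 | C=C[C@@H]1O[Si](C(C)(C)C)(C(C)(C)C)OC[C@@]12OC(C)(C)O[C@H]2[C@H](OC(=O)c2ccccc2)[C@H](O)CO | intermediate
11 | primary iodide (iodohydrin) from 10 (not isolated) | C=C[C@@H]1O[Si](C(C)(C)C)(C(C)(C)C)OC[C@@]12OC(C)(C)O[C@H]2[C@H](OC(=O)c2ccccc2)[C@H](O)CI | intermediate
12 | octa-1,7-diene, RCM precursor | C=C[C@@H]1O[Si](C(C)(C)C)(C(C)(C)C)OC[C@@]12OC(C)(C)O[C@H]2[C@H](OC(=O)c2ccccc2)C=C | intermediate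
13 | cyclohexene with 1,2-O-isopropylidene, 6,7-O-silylene and 3-O-benzoyl groups | O=C(O[C@@H]1C=C[C@@H]2O[Si](C(C)(C)C)(C(C)(C)C)OC[C@@]23OC(C)(C)O[C@@H]13)c1ccccc1 | intermediate
14 | 1,2-diol from 13 | O=C(O[C@@H]1C=C[C@@H]2O[Si](C(C)(C)C)(C(C)(C)C)OC[C@]2(O)[C@H]1O)c1ccccc1 | intermediate
15 | 2-O-acetate of 14 | O=C(O[C@@H]1C=C[C@@H]2O[Si](C(C)(C)C)(C(C)(C)C)OC[C@]2(O)[C@H]1OC(C)=O)c1ccccc1 | intermediate
16 | (1R,2S,3R,6S)-2-acetoxy-3-benzoyloxy-1-(hydroxymethyl)cyclohex-4-ene-1,6-diol | O=C(O[C@@H]1C=C[C@H](O)[C@](O)(CO)[C@H]1OC(C)=O)c1ccccc1 | intermediate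
17 | HY-N2634 | CC(=O)O[C@H]1[C@H](OC(=O)c2ccccc2)C=C[C@H](O)[C@]1(O)COC(=O)c1ccccc1 | target

**Step count:** 12 steps in total; the longest linear sequence is 12 steps from 1.

**Steps most likely to fail**

Step 3. The risk is poor or inverted facial selectivity in the vinyl addition, if a non-chelated pathway or another chelate competes with the one assumed. The fallback sets out from 4 and comes back at 7. Lactol 4 is oxidised (DMSO, Ac2O) to the γ-lactone F1. One equivalent of vinylmagnesium bromide at −78 °C gives the 1-C-vinyl hemiketal F2. Its open-chain enone form is reduced with Zn(BH4)2 (Et2O, −20 °C). Hydride then enters the chelated ketone from the face that vinyl took in the aldehyde, so the complementary C6 epimer should form, and whichever sequence gives the (S)-carbinol is used to reach 7.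

Step 4. The risk is slow alcoholysis of the hindered Si–H bond, or base-induced silyl migration and siloxane oligomers instead of ring closure. The fallback sets out from 7 and comes back at 8. The hydrosilyl group is removed with TBAF/AcOH in THF to give the triol F3. This is bridged in the classical way with t-Bu2Si(OTf)2 and 2,6-lutidine in CH2Cl2 at 0 °C, where the 1,3-diol should close to the six-membered silylene 8.

Step 7. The risk is benzoyl migration from O3 to the neighbouring secondary hydroxyl under hot imidazole before activation, or iodide formation without elimination. The fallback sets out from 10 and comes back at 12 by a Corey–Winter olefination. Thiocarbonyldiimidazole (THF, rt) converts the diol into the cyclic thionocarbonate F4. 1,3-Dimethyl-2-phenyl-1,3,2-diazaphospholidine at 40 °C then extrudes CO2 and sulfur to give 12.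

**Further compounds**

F1 | step 3 | γ-lactone from oxidation of 4 | O=C1O[C@H]([C@H]3COC(C)(C)O3)[C@@H]2OC(C)(C)O[C@]12CO[SiH](C(C)(C)C)C(C)(C)C
F2 | step 3 | 1-C-vinyl hemiketal from F1 | C=CC1(O)O[C@H]([C@H]3COC(C)(C)O3)[C@@H]2OC(C)(C)O[C@]12CO[SiH](C(C)(C)C)C(C)(C)C
F3 | step 4 | triol from desilylation of 7 | C=C[C@H](O)[C@@]1(CO)OC(C)(C)O[C@H]1[C@H](O)[C@H]1COC(C)(C)O1
F4 | step 7 | cyclic thionocarbonate of diol 10 | C=C[C@@H]1O[Si](C(C)(C)C)(C(C)(C)C)OC[C@@]12OC(C)(C)O[C@H]2[C@H](OC(=O)c2ccccc2)[C@H]1COC(=S)O1
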